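Remarks on the chemistry (assumptions):
- Bicyclic compounds are described with labdane numbering: ring A = C1–C5 and C10; ring B = C5–C10; C11 on C9; C17 is the methyl on C8; C18 (α) and C19 (β) are on C4; C20 is the β methyl on C10. "β" is the face of C20.
- The C4 configuration drawn for 14–16 (4β-ester, 4α-H) is the one expected from hydrogen transfer on the α face. Either epimer serves, because C4 is planarised in step 12.
- Compound 4 is used together with its minor 6-epimer, and 30 and 31 are C11 epimer mixtures. Both centres are removed later (steps 2 and 23).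

## Analysis of the target

The target is a normal-series labdane. It is a trans-fused decalin with a C7=C8 alkene in ring B and a six-carbon chain on C9 that ends in a 13E trisubstituted allylic ester. All five stereocentres lie on the decalin: C20 is β and axial, H-5 and H-9 are α, C4 carries an α methyl and a β, axial CH2O-isovalerate that is 1,3-diaxial to C20, and the C2 hydroxyl is α and equatorial. Three oxygens must end up different: C19 as the isovalerate, C15 as the methyl succinate, C2 free. The allylic C15 ester, the methyl ester and the two trisubstituted alkenes rule out strong acid, strong base, hydride and dissolving metal at the end. The synthesis is hard for two reasons. C4 and C10 are quaternary and flank the C5 methine. The 2α-hydroxyl is the thermodynamic but not the kinetic product of hydride reduction of a C2 ketone, because the β face of C2 is screened by the syn-axial groups on C4 and C10. C9 is a further stereocentre next to a quaternary carbon, and its chain must be attached without moving the C7=C8 alkene. The strategy rests on ring A: at the ketone level C2 is an acyl carbon, and C3 is a CH2 that can be the terminus of an acrylate whose α carbon is C4 and whose carboxyl carbon is C19. These are two acceptor carbons, which a polar reaction does not join but an acyl radical does. The rest of ring B (C5–C10 with C17, the C7=C8 alkene, a C9 carbonyl and the C5 stereocentre) maps onto (R)-carvone 1.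

## Retrosynthetic reasoning

Ester bonds at C15–O and C19–O. The target 39 is traced to the 4-methoxybenzyl ether 38, and this to diol 34 and the acid chlorides 35 and 37. The two esters are cut last because neither survives the carbanion and dissolving-metal chemistry needed earlier. C2–OH is masked meanwhile, since an equatorial secondary hydroxyl cannot be relied on to stay inert while the hindered neopentyl C19–OH is acylated. The forward reactions must first distinguish the unhindered allylic C15–OH from the axial neopentyl C19–OH (36), then acylate C19 (38).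

C2 carbinol and C11–S bond. Diol 34 comes from the bis-silyl ether 33, and this from alcohol 32. Alcohol 32 is traced to keto sulfone 31, so that one dissolving-metal step both removes the sulfone and reduces the C2 ketone. This is placed before any ester is present, because only electron-transfer reduction (protonation under thermodynamic control) gives the equatorial 2α-alcohol.

C11–C12 bond. Ketone 31 comes from ketal 30, which is cut into sulfone 24 and the allylic bromide 28 (made from prenol 25 through 26 and 27). The cut is placed here because the carbanion then sits on the hindered bicyclic partner and the electrophile is an unhindered primary allylic bromide. The 13E alkene is already fixed in 28.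

C9–C11 bond and the C9 stereocentre. Sulfone 24 goes back through sulfide 23 to alcohol 22, and this to diene 20 by hydroboration. The diene comes from the C9 ketone 15 by methylenation (16). Hydroboration must deliver hydrogen to C9 from the α face, anti to C20, and must leave the C7=C8 alkene untouched.

C4–C18 bond. Silyl ether 20 and alcohol 19 come from ester 18, which is cut to ester 16 and iodomethane 2. The enolate at C4 is exocyclic to ring A, and its β face is closed by the axial C20 and the axial ketal oxygen. The methyl group should therefore enter on the α face and leave the carboxyl carbon (C19) β.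

C2–C3 bond, ring A. Ketal 15 comes from diketo ester 14, which is cut between C2 and C3 to the phenyl selenoester 13. Both carbons are acceptors, so the bond is made by a radical. The cut also leaves a monocyclic precursor in which C5 and C10 already carry the two arms trans, so the ring fusion is not at stake in the closure.

Carvone framework. Selenoester 13 comes from acid 12, and this from the differentiated diester 11. The acrylate is traced through acid 10, enal 9 and allylic chloride 8 to the isopropenyl group of 7. The C10 quaternary centre of 7 comes from two enolate alkylations of (R)-carvone 1: first with iodomethane 2 (giving 4), then with tert-butyl bromoacetate 5 anti to the isopropenyl group.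

## Alternatives that were turned down

Alternative 1: The disconnection cuts C5–C10 and C8–C9. In the forward sense the triene A1 undergoes an intramolecular Diels–Alder reaction: its E β-methyl enoate (C9=C10) is tethered through C1–C4 to a 2-silyloxy diene (C5=C6–C7=C8), and the product is the bicyclic silyl enol ether A2.
- For it: both rings and the C5, C9 and C10 centres form in one thermal step. The C2 and C19 oxygens arrive already differentiated. The C9 ester is a direct handle for C11, so methylenation and hydroboration are not needed. On bond economy in the key step it is stronger than the chosen route.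
- Against it: the dienophile is trisubstituted and its β carbon becomes the quaternary C10, while the diene terminus C5 is neopentyl to the quaternary C4, so both bond-forming sites are congested. Facial selectivity and trans fusion depend on C2 and C4, which act only through the tether. A1 needs an acyclic quaternary stereocentre made enantioselectively. After the cycloaddition the C7 enol ether must be turned into the C7=C8 alkene, which takes about three steps and erases the C8 centre just made.
- Comparison: the chosen route buys C5 with carvone, sets C10 by a known anti alkylation, and confines the uncertain event to a single C–C bond.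

Alternative 2: The disconnection cuts C3–C4 and C3–C18. The carvone-derived diazoketone A3 forms a metal carbene at C3, which adds to the C4=C18 alkene of the silyloxymethyl-substituted vinyl arm on C5. The product is the cyclopropyl ketone A4, and reductive opening of C3–C18 would then reveal the C18 methyl.
- For it: the precursor is reached from the same starting material in a similar number of steps. C4 is created quaternary with both substituents at their final oxidation level. The enolate methylation and ester reduction of the chosen route fall away, so it is about two steps shorter after ring closure and stronger on that point.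
- Against it: the C4 configuration is fixed irreversibly by the alkene face that the carbene meets. That choice rests on a rotamer preference of the arm, not on a strong steric element. The carbene can also engage the C9 carbonyl oxygen or insert into allylic C–H bonds. The cyclopropane opening needs electron-transfer conditions that also reduce the enone, so extra ordering or protection is needed. Diazo compounds must be handled.
- Comparison: the chosen route ends its ring closure by a hydrogen transfer that tolerates the enone. It sets C4 in a separate step under the control of the axial C20.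

Alternative 3: The disconnection cuts C5–C6 and C1–C10. A Lewis acid ionises the Z allylic acetate of the acyclic A5. The E C5=C10 alkene attacks C6, and the enol silane closes ring A through C1, giving decalone A6.
- For it: two rings and the trans C5/C10 relation arise in one step. A6 already holds the C7=C8 alkene, the C19 isovalerate, the C2 ketone and a two-carbon stub on C9. The late stage would be clearly shorter than in the chosen route, and on convergence and step count after the key step it is stronger.
- Against it: A5 needs an acyclic quaternary C4 and a doubly allylic C9 stereocentre, both enantio-defined. The allyl cation can be attacked at either end. The nucleophilic alkene carbon C5 is neopentyl. Both stereocentres must enforce the same chair–chair folding, and the enol silane is open to protodesilylation. The C2 ketone of A6 would have to be reduced to the 2α-alcohol with the isovalerate present. Hydride gives the wrong epimer there, and dissolving metal is excluded.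
- Comparison: the chosen route is longer and stepwise, but each stereocentre has an identifiable control element, and C2 is reduced before any ester is in place.

Key step: step 9

## Steps

Step 1
Reactants: 1 (R)-carvone; 2 iodomethane
Product: 4 trans-6-methylcarvone (6-methyl anti to the isopropenyl group; carries some 6-epimer), via lithium dienolate of carvone 3 (not isolated)
Conditions: LiN(iPr)2, THF, −78 °C; MeI, −78 → 0 °C
Reagents that add atoms: iodomethane, CI
Why: Kinetic deprotonation takes the α′ hydrogen at C6 and the cross-conjugated enolate is C-methylated (enolate alkylation); the new centre is planarised again in step 2, so the epimer ratio does not matter.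

Step 2
Reactants: 4 trans-6-methylcarvone; 5 tert-butyl bromoacetate
Product: 7 tert-butyl 2-[1,3-dimethyl-2-oxo-6-(prop-1-en-2-yl)cyclohex-3-en-1-yl]acetate (acetate arm trans and ring methyl cis to the isopropenyl group), via lithium dienolate of 6-methylcarvone 6 (not isolated)
Conditions: LiN(iPr)2, THF, −78 °C; BrCH2CO2t-Bu, DMPU, −78 → −20 °C
Reagents that add atoms: tert-butyl bromoacetate, CC(C)(C)OC(=O)CBr
Why: Second α′ enolate alkylation; the electrophile should approach the enolate face anti to the neighbouring isopropenyl group, which sets the quaternary carbon (later C10) with the arm trans to the C5 substituent, the relation a trans-decalin needs.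

Step 3
Reactants: 7 tert-butyl ester with isopropenyl group
Product: 8 tert-butyl 2-[6-(3-chloroprop-1-en-2-yl)-1,3-dimethyl-2-oxocyclohex-3-en-1-yl]acetate
Conditions: Ca(OCl)2, CO2 (s), CH2Cl2/H2O, 0 °C
Reagents that add atoms: calcium hypochlorite, [Ca+2].[O-]Cl.[O-]Cl
Why: Ene-type allylic chlorination by HOCl picks the electron-rich 1,1-disubstituted alkene over the enone alkene; proton loss from the methyl group gives the 2-(chloromethyl)vinyl unit.

Step 4
Reactants: 8 allylic chloride
Product: 9 tert-butyl 2-[1,3-dimethyl-2-oxo-6-(3-oxoprop-1-en-2-yl)cyclohex-3-en-1-yl]acetate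
Conditions: NMO, KI (cat.), 4 Å MS, MeCN, 40 °C
Reagents that add atoms: N-methylmorpholine N-oxide, C[N+]1([O-])CCOCC1
Why: Kornblum-type oxidation: the N-oxide oxygen displaces the allylic halide (iodide catalysis) and the alkoxyammonium salt collapses to the enal under nearly neutral conditions; both allyl termini are CH2, so direct and allylic displacement give the same product.

Step 5
Reactants: 9 enal
Product: 10 2-[2-(2-tert-butoxy-2-oxoethyl)-2,4-dimethyl-3-oxocyclohex-4-en-1-yl]prop-2-enoic acid
Conditions: NaClO2, NaH2PO4, 2-methylbut-2-ene, t-BuOH/H2O, 0 °C → rt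
Reagents that add atoms: sodium chlorite, [Na+].[O-]Cl=O
Why: Pinnick oxidation is selective for the aldehyde; the alkene scavenger removes HOCl, so the enone and the acrylic double bond are left alone.

Step 6
Reactants: 10 acrylic acid; 2 iodomethane
Product: 11 methyl 2-[2-(2-tert-butoxy-2-oxoethyl)-2,4-dimethyl-3-oxocyclohex-4-en-1-yl]prop-2-enoate
Conditions: MeI, K2CO3, DMF, 0 °C → rt
Reagents that add atoms: iodomethane, CI
Why: O-Alkylation of the carboxylate (SN2) under mild base; the tert-butyl ester and the enone do not react.

Step 7
Reactants: 11 methyl/tert-butyl diester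
Product: 12 2-[6-(3-methoxy-3-oxoprop-1-en-2-yl)-1,3-dimethyl-2-oxocyclohex-3-en-1-yl]acetic acid
Conditions: CF3CO2H, CH2Cl2, 0 °C → rt
Reagents that add atoms: none
Why: Acidolysis of the tert-butyl ester through the tert-butyl cation frees only the acetic acid arm; the methyl acrylate is stable to these conditions.

Step 8
Reactants: 12 carboxylic acid
Product: 13 methyl 2-{2,4-dimethyl-3-oxo-2-[2-oxo-2-(phenylselanyl)ethyl]cyclohex-4-en-1-yl}prop-2-enoate (Se-phenyl selenoester; arm on the quaternary carbon trans to the acrylate)
Conditions: N-(phenylseleno)phthalimide, Bu3P, CH2Cl2, −30 °C → rt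
Reagents that add atoms: N-(phenylseleno)phthalimide, O=C1N([Se]c2ccccc2)C(=O)c2ccccc12
Why: Phosphine-mediated selenoesterification through an acyloxyphosphonium ion that is captured by the selenolate; phthalimide takes up the proton, so no free selenol builds up to add to the acrylate.

Step 9
Reactants: 13 phenyl selenoester
Product: 14 methyl 4a,6-dimethyl-3,5-dioxo-1,2,3,4,4a,5,8,8a-octahydronaphthalene-1-carboxylate (labdane numbering: trans-decalin, 2-oxo, 9-oxo, C7=C8, 10β-CH3, 5α-H, 4β-CO2Me, 4α-H)
Conditions: Bu3SnH (slow addition), AIBN, PhH (0.01 M), 80 °C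
Reagents that add atoms: none
Why: The stannyl radical abstracts the phenylseleno group and frees the C2 acyl radical, a nucleophilic σ radical, which adds to C3, the unsubstituted CH2 end of the acrylate; the ester-stabilised C4 radical then takes hydrogen from Bu3SnH and carries the chain. The closest known reaction type is the tin-hydride-mediated 6-endo-trig cyclisation of hex-5-enoyl radicals from phenyl selenoesters onto 1,1-disubstituted electron-poor alkenes. Ring A closes in the 6-endo mode; the 5-exo path would need attack at the fully substituted, ester-bearing C4 and is disfavoured by both sterics and polarity. The ring fusion is not made here, because C5 and C10 already hold the two arms trans and diequatorial, so a chair-like closure can only give the trans-decalin. The one new stereocentre, C4, is set by hydrogen transfer to the planar radical on the α face, anti to the axial C20; it is provisional, since C4 is planarised in step 12. The step needs cyclisation to outrun direct reduction to the aldehyde and loss of CO; high dilution, slow hydride addition and the slow decarbonylation of a primary acyl radical serve this. It also needs the acrylate to be preferred over the ring B enone. Attack at the enone carbon C7 would give a bicyclo[2.2.2]octane and requires the C10 arm axial, which forces the C5 acrylate axial too, so in the populated diequatorial conformer only the acrylate is within reach.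

Step 10
Reactants: 14 diketo ester
Product: 15 C2 ethylene ketal of 14 (spiro-1,3-dioxolane at C2; C9 enone and 4β-CO2Me unchanged)
Conditions: HOCH2CH2OH, PPTS, PhH, reflux (Dean–Stark)
Reagents that add atoms: ethylene glycol, OCCO
Why: Acid-catalysed ketalisation is chemoselective for the saturated, unhindered C2 ketone; the C9 ketone is conjugated and flanked by the quaternary C10 and the substituted C8.

Step 11
Reactants: 15 keto ketal
Product: 16 9-methylidene diene ester (C9=C11 exocyclic, conjugated with C7=C8; C2 ketal; 4β-CO2Me)
Conditions: Ph3PCH3Br, KN(SiMe3)2, THF, 0 °C; then 15, 0 → 65 °C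
Reagents that add atoms: methyltriphenylphosphonium bromide, C[P+](c1ccccc1)(c1ccccc1)c1ccccc1.[Br-]
Why: Wittig methylenation; the small unstabilised ylide adds 1,2 to the hindered enone on heating, and the hindered secondary ester is not attacked; any C4 enolate is reprotonated on the α face at work-up.

Step 12
Reactants: 16 diene ester; 2 iodomethane
Product: 18 methyl ester with quaternary C4 (4α-CH3 and 4β-CO2Me; C2 ketal; C7=C8 and C9=C11), via lithium ester enolate 17 (not isolated)
Conditions: LiN(iPr)2, THF, −78 → −30 °C; MeI, DMPU, −78 → 0 °C
Reagents that add atoms: iodomethane, CI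
Why: Ester enolate alkylation; the β face of the exocyclic enolate is blocked by the 1,3-diaxial C20 and the axial ketal oxygen, so the methyl group should enter on the α face, leaving C19 β and axial as in the target.

Step 13
Reactants: 18 methyl ester
Product: 19 C19 primary alcohol (4β-CH2OH, 4α-CH3; C2 ketal; diene)
Conditions: LiAlH4, THF, 0 °C → reflux
Reagents that add atoms: none
Why: Hydride reduction of the hindered neopentyl ester to the alcohol; the ketal and the unactivated diene are inert.

Step 14
Reactants: 19 alcohol
Product: 20 C19 triisopropylsilyl ether of 19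
Conditions: i-Pr3SiOTf, 2,6-lutidine, CH2Cl2, 0 °C → rt
Reagents that add atoms: triisopropylsilyl triflate, CC(C)[Si](OS(=O)(=O)C(F)(F)F)(C(C)C)C(C)C
Why: The silyl triflate silylates even an axial neopentyl alcohol; the group is chosen because it survives aqueous acid, organolithium and dissolving metal and is removed by fluoride.

Step 15
Reactants: 20 diene
Product: 22 C11 alcohol (9β-CH2OH with 9α-H; C7=C8 retained; C2 ketal; 19-O-silyl), via B-alkyl-9-BBN adduct 21 (not isolated)
Conditions: 9-BBN, THF, 0 → 50 °C; then NaOH, H2O2, 0 °C → rt
Reagents that add atoms: 9-borabicyclo[3.3.1]nonane (boron stands in 21 only), B1C2CCCC1CCC2; hydrogen peroxide, OO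
Why: Hydroboration–oxidation; the bulky borane adds only to the terminal CH2 of the diene and delivers hydrogen to C9 from the α face, anti to the axial C20, which sets 9α-H with C11 equatorial.

Step 16
Reactants: 22 C11 alcohol
Product: 23 C11 phenyl sulfide (9β-CH2SPh)
Conditions: PhSSPh, Bu3P, pyridine, 60 °C
Reagents that add atoms: diphenyl disulfide, c1ccc(cc1)SSc1ccccc1
Why: Phosphine–disulfide thioetherification: the alkoxyphosphonium ion of the primary alcohol is displaced by thiolate at C11; no other hydroxyl is free.

Step 17
Reactants: 23 sulfide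
Product: 24 C11 phenyl sulfone (9β-CH2SO2Ph; C2 ketal; 19-O-silyl; C7=C8)
Conditions: (NH4)6Mo7O24·4H2O (cat.), 30% H2O2, EtOH, 0 °C → rt
Reagents that add atoms: hydrogen peroxide, OO
Why: Molybdate-catalysed peroxide oxidation takes sulfur to the sulfone much faster than it epoxidises a trisubstituted alkene.

Step 18
Reactants: 25 prenol (3-methylbut-2-en-1-ol)
Product: 26 triisopropyl(3-methylbut-2-enyloxy)silane
Conditions: i-Pr3SiCl, imidazole, CH2Cl2, rt
Reagents that add atoms: chlorotriisopropylsilane, CC(C)[Si](Cl)(C(C)C)C(C)C
Why: Standard silylation of a primary allylic alcohol.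

Step 19
Reactants: 26 prenyl silyl ether
Product: 27 (E)-2-methyl-4-(triisopropylsilyloxy)but-2-en-1-ol
Conditions: SeO2 (cat.), t-BuOOH, salicylic acid (cat.), CH2Cl2, rt
Reagents that add atoms: selenium dioxide, O=[Se]=O; tert-butyl hydroperoxide, CC(C)(C)OO
Why: Allylic oxidation by an ene reaction and [2,3] shift; with a gem-dimethyl alkene it oxidises the E methyl group, which fixes the 13E geometry of the side chain.

Step 20
Reactants: 27 allylic alcohol
Product: 28 (E)-(4-bromo-3-methylbut-2-enyloxy)triisopropylsilane
Conditions: CBr4, PPh3, CH2Cl2, 0 °C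
Reagents that add atoms: carbon tetrabromide, BrC(Br)(Br)Br
Why: Appel bromination of a primary allylic alcohol under neutral conditions keeps the alkene geometry.

Step 21
Reactants: 24 sulfone; 28 allylic bromide
Product: 30 11-(phenylsulfonyl)-2,2-(ethylenedioxy)-15,19-bis(triisopropylsilyloxy)labda-7,13E-diene (C11 epimers), via lithiated sulfone 29 (not isolated)
Conditions: n-BuLi, THF, −78 °C; then 28, DMPU, −78 → −20 °C
Reagents that add atoms: bromide 28, CC(C)[Si](OC/C=C(\C)CBr)(C(C)C)C(C)C
Why: Julia-type alkylation: the sulfonyl carbanion on the hindered C11 displaces the unhindered primary allylic bromide at carbon (SN2) with the E alkene intact; the new C11 centre is removed in step 23.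

Step 22
Reactants: 30 ketal
Product: 31 11-(phenylsulfonyl)-15,19-bis(triisopropylsilyloxy)labda-7,13E-dien-2-one (C11 epimers)
Conditions: PPTS, acetone/H2O, 55 °C
Reagents that add atoms: water, O
Why: Mild acid hydrolysis of the dioxolane, helped by the syn-axial strain between the ketal oxygen and the C4 and C10 substituents; the triisopropylsilyl ethers and the alkenes tolerate it.

Step 23
Reactants: 31 keto sulfone
Product: 32 15,19-bis(triisopropylsilyloxy)labda-7,13E-dien-2α-ol
Conditions: Li, NH3 (l), THF, t-BuOH, −78 °C; NH4Cl
Reagents that add atoms: none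
Why: Dissolving-metal reduction does two jobs: it cleaves the C11–S bond (reductive desulfonylation) and reduces the C2 ketone through the ketyl under thermodynamic control. Protonation gives the equatorial 2α-alcohol, whereas hydride would attack from the open α face and give the 2β-epimer.

Step 24
Reactants: 32 secondary alcohol
Product: 33 2α-(4-methoxybenzyloxy)-15,19-bis(triisopropylsilyloxy)labda-7,13E-diene
Conditions: NaH, 4-MeOC6H4CH2Cl, Bu4NI (cat.), THF/DMF, 0 °C → rt
Reagents that add atoms: 4-methoxybenzyl chloride, COc1ccc(CCl)cc1
Why: Williamson etherification of the only free hydroxyl; this ether is stable to fluoride and acylation and is removed oxidatively at the end without touching esters.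

Step 25
Reactants: 33 bis-silyl ether
Product: 34 2α-(4-methoxybenzyloxy)labda-7,13E-diene-15,19-diol
Conditions: Bu4NF, THF, rt → 50 °C
Reagents that add atoms: none
Why: Fluoride cleaves both silyl ethers; the axial neopentyl one needs warming.

Step 26
Reactants: 34 diol; 35 methyl 4-chloro-4-oxobutanoate
Product: 36 methyl 19-hydroxy-2α-(4-methoxybenzyloxy)labda-7,13E-dien-15-yl butanedioate
Conditions: 35 (1.05 equiv), 2,4,6-collidine, CH2Cl2, −78 → −40 °C
Reagents that add atoms: methyl 4-chloro-4-oxobutanoate, COC(=O)CCC(=O)Cl
Why: Chemoselective acylation with an acid chloride and a hindered pyridine at low temperature; the unhindered allylic C15–OH should react well ahead of the axial neopentyl C19–OH.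

Step 27
Reactants: 36 C19 alcohol; 37 3-methylbutanoyl chloride
Product: 38 methyl 2α-(4-methoxybenzyloxy)-19-(3-methylbutanoyloxy)labda-7,13E-dien-15-yl butanedioate
Conditions: 37, pyridine, DMAP (cat.), CH2Cl2, 0 °C → rt
Reagents that add atoms: 3-methylbutanoyl chloride, CC(C)CC(=O)Cl
Why: DMAP-catalysed acylation of the remaining hindered primary alcohol; no other hydroxyl is free, so excess reagent can be used.

Step 28
Reactants: 38 4-methoxybenzyl ether
Product: 39 methyl 2α-hydroxy-19-(3-methylbutanoyloxy)labda-7,13E-dien-15-yl butanedioate (target)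
Conditions: DDQ, CH2Cl2/pH 7 buffer, 0 °C
Reagents that add atoms: none
Why: Oxidative cleavage of the electron-rich benzyl ether by hydride abstraction and hydrolysis of the oxocarbenium ion; the three esters and both trisubstituted alkenes are inert, and the 2α-hydroxyl has no acyl group within reach for migration.

## Compound list

1 | (R)-carvone | CC(=C)[C@@H]1CC=C(C)C(=O)C1 | starting material
2 | iodomethane | CI | starting material
3 | lithium dienolate of carvone | CC(=C)[C@@H]1CC=C(C)C(O[Li])=C1 | intermediate (not isolated)
4 | trans-6-methylcarvone (with minor 6-epimer) | CC(=C)[C@@H]1CC=C(C)C(=O)[C@H]1C | intermediate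
5 | tert-butyl bromoacetate | CC(C)(C)OC(=O)CBr | starting material
6 | lithium dienolate of 6-methylcarvone | CC(=C)[C@@H]1CC=C(C)C(O[Li])=C1C | intermediate (not isolated)
7 | tert-butyl 2-[1,3-dimethyl-2-oxo-6-(prop-1-en-2-yl)cyclohex-3-en-1-yl]acetate (arm trans to isopropenyl) | CC(C)(C)OC(=O)C[C@]1(C)C(=O)C(C)=CC[C@H]1C(C)=C | intermediate
8 | tert-butyl 2-[6-(3-chloroprop-1-en-2-yl)-1,3-dimethyl-2-oxocyclohex-3-en-1-yl]acetate | CC(C)(C)OC(=O)C[C@]1(C)C(=O)C(C)=CC[C@H]1C(=C)CCl | intermediate
9 | tert-butyl 2-[1,3-dimethyl-2-oxo-6-(3-oxoprop-1-en-2-yl)cyclohex-3-en-1-yl]acetate | CC(C)(C)OC(=O)C[C@]1(C)C(=O)C(C)=CC[C@H]1C(=C)C=O | intermediate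
10 | 2-[2-(2-tert-butoxy-2-oxoethyl)-2,4-dimethyl-3-oxocyclohex-4-en-1-yl]prop-2-enoic acid | CC(C)(C)OC(=O)C[C@]1(C)C(=O)C(C)=CC[C@H]1C(=C)C(=O)O | intermediate
11 | methyl 2-[2-(2-tert-butoxy-2-oxoethyl)-2,4-dimethyl-3-oxocyclohex-4-en-1-yl]prop-2-enoate | CC(C)(C)OC(=O)C[C@]1(C)C(=O)C(C)=CC[C@H]1C(=C)C(=O)OC | intermediate
12 | 2-[6-(3-methoxy-3-oxoprop-1-en-2-yl)-1,3-dimethyl-2-oxocyclohex-3-en-1-yl]acetic acid | OC(=O)C[C@]1(C)C(=O)C(C)=CC[C@H]1C(=C)C(=O)OC | intermediate
13 | Se-phenyl selenoester of 12 (key-step precursor) | O=C(C[C@]1(C)C(=O)C(C)=CC[C@H]1C(=C)C(=O)OC)[Se]c1ccccc1 | intermediate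
14 | 2,9-dioxo trans-decalin with 4β-CO2Me, C7=C8, 10β-CH3, 5α-H (key-step product) | O=C1C(C)=CC[C@H]2[C@@H](C(=O)OC)CC(=O)C[C@]12C | intermediate
15 | C2 ethylene ketal of 14 | O=C1C(C)=CC[C@H]2[C@@H](C(=O)OC)CC3(OCCO3)C[C@]12C | intermediate
16 | 9-methylidene diene ester, C2 ketal | C=C1C(C)=CC[C@H]2[C@@H](C(=O)OC)CC3(OCCO3)C[C@]12C | intermediate
17 | lithium ester enolate at C4 | C=C1C(C)=CC[C@H]2C(=C(OC)O[Li])CC3(OCCO3)C[C@]12C | intermediate (not isolated)
18 | 4α-methyl 4β-methoxycarbonyl diene ketal | C=C1C(C)=CC[C@H]2[C@@](C)(C(=O)OC)CC3(OCCO3)C[C@]12C | intermediate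
19 | C19 alcohol (4β-CH2OH) diene ketal | C=C1C(C)=CC[C@H]2[C@@](C)(CO)CC3(OCCO3)C[C@]12C | intermediate
20 | C19 triisopropylsilyl ether diene ketal | C=C1C(C)=CC[C@H]2[C@@](C)(CO[Si](C(C)C)(C(C)C)C(C)C)CC3(OCCO3)C[C@]12C | intermediate
21 | B-alkyl-9-BBN adduct at C11 (9α-H) | C(B1C2CCCC1CCC2)[C@H]1C(C)=CC[C@H]2[C@@](C)(CO[Si](C(C)C)(C(C)C)C(C)C)CC3(OCCO3)C[C@]12C | intermediate (not isolated)
22 | C11 alcohol (9β-CH2OH, 9α-H), C7=C8, C2 ketal, 19-O-silyl | OC[C@H]1C(C)=CC[C@H]2[C@@](C)(CO[Si](C(C)C)(C(C)C)C(C)C)CC3(OCCO3)C[C@]12C | intermediate
23 | C11 phenyl sulfide | c1ccccc1SC[C@H]1C(C)=CC[C@H]2[C@@](C)(CO[Si](C(C)C)(C(C)C)C(C)C)CC3(OCCO3)C[C@]12C | intermediate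
24 | C11 phenyl sulfone | O=S(=O)(c1ccccc1)C[C@H]1C(C)=CC[C@H]2[C@@](C)(CO[Si](C(C)C)(C(C)C)C(C)C)CC3(OCCO3)C[C@]12C | intermediate
25 | prenol (3-methylbut-2-en-1-ol) | CC(C)=CCO | starting material
26 | triisopropyl(3-methylbut-2-enyloxy)silane | CC(C)=CCO[Si](C(C)C)(C(C)C)C(C)C | intermediate
27 | (E)-2-methyl-4-(triisopropylsilyloxy)but-2-en-1-ol | CC(C)[Si](OC/C=C(\C)CO)(C(C)C)C(C)C | intermediate
28 | (E)-(4-bromo-3-methylbut-2-enyloxy)triisopropylsilane | CC(C)[Si](OC/C=C(\C)CBr)(C(C)C)C(C)C | intermediate
29 | lithiated sulfone (C11 carbanion of 24) | [Li]C([C@H]1C(C)=CC[C@H]2[C@@](C)(CO[Si](C(C)C)(C(C)C)C(C)C)CC3(OCCO3)C[C@]12C)S(=O)(=O)c1ccccc1 | intermediate (not isolated)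
30 | 11-(phenylsulfonyl)-2,2-(ethylenedioxy)-15,19-bis(triisopropylsilyloxy)labda-7,13E-diene (C11 epimers) | CC(C)[Si](OC/C=C(\C)CC([C@H]1C(C)=CC[C@H]2[C@@](C)(CO[Si](C(C)C)(C(C)C)C(C)C)CC3(OCCO3)C[C@]12C)S(=O)(=O)c1ccccc1)(C(C)C)C(C)C | intermediate
31 | 11-(phenylsulfonyl)-15,19-bis(triisopropylsilyloxy)labda-7,13E-dien-2-one (C11 epimers) | CC(C)[Si](OC/C=C(\C)CC([C@H]1C(C)=CC[C@H]2[C@@](C)(CO[Si](C(C)C)(C(C)C)C(C)C)CC(=O)C[C@]12C)S(=O)(=O)c1ccccc1)(C(C)C)C(C)C | intermediate
32 | 15,19-bis(triisopropylsilyloxy)labda-7,13E-dien-2α-ol | CC(C)[Si](OC/C=C(\C)CC[C@H]1C(C)=CC[C@H]2[C@@](C)(CO[Si](C(C)C)(C(C)C)C(C)C)C[C@H](O)C[C@]12C)(C(C)C)C(C)C | intermediate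
33 | 2α-(4-methoxybenzyloxy)-15,19-bis(triisopropylsilyloxy)labda-7,13E-diene | CC(C)[Si](OC/C=C(\C)CC[C@H]1C(C)=CC[C@H]2[C@@](C)(CO[Si](C(C)C)(C(C)C)C(C)C)C[C@H](OCc3ccc(OC)cc3)C[C@]12C)(C(C)C)C(C)C | intermediate
34 | 2α-(4-methoxybenzyloxy)labda-7,13E-diene-15,19-diol | OC/C=C(\C)CC[C@H]1C(C)=CC[C@H]2[C@@](C)(CO)C[C@H](OCc3ccc(OC)cc3)C[C@]12C | intermediate
35 | methyl 4-chloro-4-oxobutanoate | COC(=O)CCC(=O)Cl | starting material
36 | methyl 19-hydroxy-2α-(4-methoxybenzyloxy)labda-7,13E-dien-15-yl butanedioate | COC(=O)CCC(=O)OC/C=C(\C)CC[C@H]1C(C)=CC[C@H]2[C@@](C)(CO)C[C@H](OCc3ccc(OC)cc3)C[C@]12C | intermediate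
37 | 3-methylbutanoyl chloride | CC(C)CC(=O)Cl | starting material
38 | methyl 2α-(4-methoxybenzyloxy)-19-(3-methylbutanoyloxy)labda-7,13E-dien-15-yl butanedioate | COC(=O)CCC(=O)OC/C=C(\C)CC[C@H]1C(C)=CC[C@H]2[C@@](C)(COC(=O)CC(C)C)C[C@H](OCc3ccc(OC)cc3)C[C@]12C | intermediate
39 | methyl 2α-hydroxy-19-(3-methylbutanoyloxy)labda-7,13E-dien-15-yl butanedioate | COC(=O)CCC(=O)OC/C=C(\C)CC[C@H]1C(C)=CC[C@H]2[C@@](C)(COC(=O)CC(C)C)C[C@H](O)C[C@]12C | target

## Step count and least certain steps

Total step count: 28. Longest linear sequence: 25 (steps 1–17 and 21–28); steps 18–20 make bromide 28.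

Step 9 (key step). The likeliest failure is hydrogen transfer to the acyl radical before ring closure, which would leave the uncyclised aldehyde. Bridged closure onto the enone is possible if the diaxial conformer is more accessible than expected. Fallback, a polar umpolung of the same bond: acid 12 is activated as its isobutyl mixed carbonic anhydride and reduced with NaBH4 at −15 °C to the primary alcohol F1. Dess–Martin periodinane gives the aldehyde F2. An intramolecular Stetter reaction (thiazolium salt, Et3N, EtOH, 70 °C) makes C2 an acyl anion equivalent that adds to the same acrylate carbon C3. The route is rejoined at 14.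

Step 4. Displacement of the allylic chloride by the N-oxide may be slow, and the 2-substituted acrolein may oligomerise or isomerise under prolonged warming with amine. Fallback through the alcohol oxidation level: chloride 8 is treated with KOAc and Bu4NI (cat.) in DMF to give the allylic acetate F3. Methanolysis (K2CO3, MeOH, 0 °C) gives the allylic alcohol F4, and MnO2 in CH2Cl2 gives enal 9.

Step 11. The ylide may act as a base (γ-deprotonation of the enone) and not add, because the C9 carbonyl lies between a quaternary carbon and a substituted alkene carbon. It may also be acylated by the ester. Fallback, a two-step Peterson olefination with a less basic, more nucleophilic reagent: ketone 15 is treated with Me3SiCH2MgCl and CeCl3 in THF at −78 → 0 °C to give the β-hydroxysilane F5. KH in THF then induces syn-elimination to diene 16.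

Step 23. Desulfonylation may stall through α-deprotonation of the sulfone by the amide that builds up. Reductive loss of the allylic silyloxy group at C15 may compete. Fallback that separates the two reductions and avoids solvated electrons at the ketone stage: sulfone 30 is desulfonylated with Na(Hg) and Na2HPO4 in MeOH/THF at −20 °C to the ketal F6. Hydrolysis (PPTS, acetone/H2O) gives the sulfone-free ketone F7. An equilibrating Meerwein–Ponndorf–Verley reduction (Al(OiPr)3, i-PrOH, trace acetone, reflux) gives the more stable equatorial alcohol 32.

Step 26. Discrimination between the two primary hydroxyls may be insufficient and lead to acylation at C19 or at both sites. Fallback that reverses the order of acylation with a temporary silyl group: diol 34 is silylated at the allylic position with t-BuMe2SiCl and imidazole at −20 °C to give the mono-silyl ether F8. Acylation with 37, pyridine and DMAP gives the isovalerate F9. HF·pyridine in THF frees the C15 alcohol F10, and acylation with 35 and pyridine gives 38.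

## Further compounds

F1 | step 9 | methyl 2-[2-(2-hydroxyethyl)-2,4-dimethyl-3-oxocyclohex-4-en-1-yl]prop-2-enoate | OCC[C@]1(C)C(=O)C(C)=CC[C@H]1C(=C)C(=O)OC
F2 | step 9 | methyl 2-[2,4-dimethyl-3-oxo-2-(2-oxoethyl)cyclohex-4-en-1-yl]prop-2-enoate | O=CC[C@]1(C)C(=O)C(C)=CC[C@H]1C(=C)C(=O)OC
F3 | step 4 | tert-butyl 2-[6-(3-acetoxyprop-1-en-2-yl)-1,3-dimethyl-2-oxocyclohex-3-en-1-yl]acetate | CC(C)(C)OC(=O)C[C@]1(C)C(=O)C(C)=CC[C@H]1C(=C)COC(C)=O
F4 | step 4 | tert-butyl 2-[6-(3-hydroxyprop-1-en-2-yl)-1,3-dimethyl-2-oxocyclohex-3-en-1-yl]acetate | CC(C)(C)OC(=O)C[C@]1(C)C(=O)C(C)=CC[C@H]1C(=C)CO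
F5 | step 11 | 9-hydroxy-9-(trimethylsilylmethyl) adduct of 15 (C9 epimers) | C[Si](C)(C)CC1(O)C(C)=CC[C@H]2[C@@H](C(=O)OC)CC3(OCCO3)C[C@]12C
F6 | step 23 | 2,2-(ethylenedioxy)-15,19-bis(triisopropylsilyloxy)labda-7,13E-diene | CC(C)[Si](OC/C=C(\C)CC[C@H]1C(C)=CC[C@H]2[C@@](C)(CO[Si](C(C)C)(C(C)C)C(C)C)CC3(OCCO3)C[C@]12C)(C(C)C)C(C)C
F7 | step 23 | 15,19-bis(triisopropylsilyloxy)labda-7,13E-dien-2-one | CC(C)[Si](OC/C=C(\C)CC[C@H]1C(C)=CC[C@H]2[C@@](C)(CO[Si](C(C)C)(C(C)C)C(C)C)CC(=O)C[C@]12C)(C(C)C)C(C)C
F8 | step 26 | 15-(tert-butyldimethylsilyloxy)-2α-(4-methoxybenzyloxy)labda-7,13E-dien-19-ol | CC(C)(C)[Si](C)(C)OC/C=C(\C)CC[C@H]1C(C)=CC[C@H]2[C@@](C)(CO)C[C@H](OCc3ccc(OC)cc3)C[C@]12C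
F9 | step 26 | 15-(tert-butyldimethylsilyloxy)-2α-(4-methoxybenzyloxy)labda-7,13E-dien-19-yl 3-methylbutanoate | CC(C)(C)[Si](C)(C)OC/C=C(\C)CC[C@H]1C(C)=CC[C@H]2[C@@](C)(COC(=O)CC(C)C)C[C@H](OCc3ccc(OC)cc3)C[C@]12C
F10 | step 26 | 15-hydroxy-2α-(4-methoxybenzyloxy)labda-7,13E-dien-19-yl 3-methylbutanoate | OC/C=C(\C)CC[C@H]1C(C)=CC[C@H]2[C@@](C)(COC(=O)CC(C)C)C[C@H](OCc3ccc(OC)cc3)C[C@]12C
A1 | alternative 1 | acyclic triene with E β-methyl enoate and 2-silyloxy diene | C/C=C(O[Si](C)(C)C(C)(C)C)/C=C/[C@@](C)(COCc1ccc(OC)cc1)C[C@H](O[Si](C)(C)C(C)(C)C)C/C(C)=C/C(=O)OC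
A2 | alternative 1 | trans-fused bicyclic silyl enol ether with C9 ester | COC(=O)[C@H]1[C@@H](C)C(O[Si](C)(C)C(C)(C)C)=C[C@H]2[C@@](C)(COCc3ccc(OC)cc3)C[C@H](O[Si](C)(C)C(C)(C)C)C[C@]12C
A3 | alternative 2 | carvone-derived diazoketone with silyloxymethyl-substituted vinyl arm | [N-]=[N+]=CC(=O)C[C@]1(C)C(=O)C(C)=CC[C@H]1C(=C)CO[Si](C)(C)C(C)(C)C
A4 | alternative 2 | tricyclic cyclopropyl ketone (C3–C4–C18 ring) | O=C1C(C)=CC[C@H]2[C@]3(CO[Si](C)(C)C(C)(C)C)C[C@@H]3C(=O)C[C@]12C
A5 | alternative 3 | acyclic Z allylic acetate with E C5=C10 alkene and C2 enol silane | C=C(O[Si](C)(C)C)C[C@](C)(COC(=O)CC(C)C)/C=C(\C)[C@@H](CCO[Si](c1ccccc1)(c1ccccc1)C(C)(C)C)/C(C)=C\COC(C)=O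
A6 | alternative 3 | 2-oxo trans-decalin with C7=C8 alkene, C19 isovalerate and C12 silyl ether | CC(C)(C)[Si](OCC[C@H]1C(C)=CC[C@H]2[C@@](C)(COC(=O)CC(C)C)CC(=O)C[C@]12C)(c1ccccc1)c1ccccc1
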